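## The problem

Labels used throughout: K is the ketone carbon; ring A is the dihydroxybenzo ring bonded to K and, at the neighbouring carbon a2, to C7; ring B is the dihydroxybenzo ring shared by both carbocycles; C7 is the seven-ring methine bearing 4-hydroxyphenyl; C8 is the methine common to both carbocycles; C9 is the five-ring methine bearing 4-hydroxyphenyl; C10 is the five-ring methine bearing 3,5-dihydroxyphenyl.

The target 18 is a tetracyclic heptaphenol. A 1,2,3-trisubstituted indane (C8, C9, C10 on ring B) is joined through C8 and the adjacent ring B carbon to a seven-membered ketone ring, in which K links ring B to ring A and C7 links ring A back to C8. The four contiguous methines C7 (S), C8 (R), C9 (S) and C10 (S) are all trans. Only C10 has to be set in the absolute sense: C9 is epimerisable next to an indanone carbonyl and settles trans to the C10 aryl group, C8 can be introduced anti to the C9 aryl group, and C7 can follow C8 inside the seven-membered ring. K is a crowded, tri-ortho-substituted benzophenone, and the ring B carbon that carries it is only one of several equally electron-rich aromatic positions, so its substituent has to be fixed before the C10 resorcinol ring is present. Seven phenols call for one robust protecting group removed at the end. The doubly benzylic methines, the electron-rich rings and any leaving group at C8 (which would eliminate to a conjugated indene) do not tolerate strong oxidants, hot acid or base late in the route. The feature that makes the key step possible is that C7 and C8 are neighbouring benzylic carbons that are both electrophiles in their natural precursors: C7 as the exocyclic carbon of the para-quinone methide of its own 4-hydroxyphenyl group, C8 as a benzylic bromide. K already ties rings A and B together and holds the two carbons within bonding distance, so a one-electron reduction can join them and close the seven-membered ring.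

## Retrosynthesis

**18 to 16 (no skeletal bond).** 18 is traced to its hexamethyl ether 17 and then to 16, whose C7 aryl group carries two tert-butyl groups beside a free phenol. Methyl ethers survive every organometallic, acidic and photochemical step. The tert-butyl groups are what make the quinone methide of 15 isolable. They are removed by transfer to an arene before ether cleavage, while the molecule is still soluble and unchelated. The forward steps must dealkylate without breaking the C7–aryl bond and then cleave six ethers without epimerisation.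

**16 to 15 (C7–C8, seven-membered ring).** The neighbouring cuts are K–ring B (an acylation at a carbon that competes with the C10 aryl ring) and a2–C7 (which would need C7 as a separate stereocentre). Cutting C7–C8 removes one ring and two stereocentres at once and leaves an open benzophenone, 15, whose two reacting carbons are already held close by K. The forward reaction must generate the C8 radical next to a reducible quinone methide, close the ring faster than hydrogen transfer, bond anti to the C9 aryl group and place H7 trans to H8.

**15 to 14 to 13 (functional groups only).** The quinone methide of 15 comes from the benzylphenol 14 by dehydrogenation at C7, and the bromide of 14 from the alcohol 13. Carrying C7 as a 3,5-di-tert-butyl-4-hydroxybenzyl group is preferred to an aldehyde that would be condensed later, because the benzylphenol passes untouched through aryllithium and hydride steps. The quinone methide reacts with hydride, phosphines and organometallics, so it is unmasked last, after the bromide is in place.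

**13 to 11 and 4 (K–ring B).** A Friedel–Crafts acylation of ring B would not be selective once the C10 aryl ring is present, and the K–ring A bond lies meta to both methoxy groups of ring A. A bromine atom is therefore placed on ring B from the start and exchanged for lithium (12), which is acylated by the Weinreb amide 4. The cut divides the molecule into two halves of similar size. The forward step must tolerate the free alkoxide at C8 and stop at the ketone.

**4 to 2 and 3 (a2–C7).** The ring A half is the Weinreb amide 2 benzylated at C2 by the benzylic alcohol 3. That position is para to one methoxy group and ortho to the other and is where this substitution pattern takes electrophiles. One step delivers ring A, the K carbon and the whole C7 unit.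

**11 to 10 (absolute configuration).** The alcohol at C8 is needed in any case, so the reduction of the racemic indanone 10 is run as a catalytic kinetic resolution. No catalytic asymmetric Nazarov closure is established for 2-aryl chalcones of this type, and C10 cannot be equilibrated, so resolution at the first chiral intermediate is the conservative choice. Half of 10 is given up for it.

**10 to 9 (ring B–C10, five-membered ring).** A Nazarov cyclisation forms the bond at the ring B carbon that is ortho and para to the methoxy groups. The alternative closure, an acylation forming the C8–ring B bond, would have to occur meta to both methoxy groups. C9 becomes trans by enolisation.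

**9 to 1.** 9 is the Knoevenagel product of the deoxybenzoin 7 and the aldehyde 8. 7 comes from the bromo Weinreb amide 5 and the benzylic Grignard reagent 6. 5 comes from 2 by bromination at the same C2 position used in the ring A branch, and 2 from the acid chloride 1. The single intermediate 2 therefore feeds both halves.

## Roads not taken

**Alternative 1:** Ring B itself is cut and rebuilt by a benzannulation. Photolysis of an unsaturated diazo ketone on a fully substituted cyclopentene gives a vinylketene by Wolff shift; this adds an alkoxyalkyne, ring-opens and electrocyclises to the indane A1, in which ring B appears as a phenol and an ethyl ether and the ring A ester is not yet cyclised.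
- Merits: the oxygen pattern of ring B is dictated by the annulation, no electrophilic substitution on an electron-rich ring is needed, and the seven-membered ring can then be closed by a classical intramolecular acylation. Every reaction type is known, which the chosen plan cannot claim for its ring closure.
- Weak points: the cyclopentene precursor must already carry C7 to C10 in the right configuration, without the thermodynamic help of an indanone and with C7 set in an open chain. The hindered diazo ketone and its photochemistry are delicate, the ethyl ether adds a second deprotection mode, and the route is much longer.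
- Comparison: the chosen plan sets against the lower precedent of its key step a short convergent route from four aromatic building blocks, with C7 and C8 set in one ring-forming event.

**Alternative 2:** The C9–C10 bond is cut. A diaryl hydrazone on ring B is oxidised to the diazo compound and a chiral dirhodium catalyst such as Rh2(PTAD)4 of the appropriate hand inserts the C10 carbene into a benzylic C9–H bond, giving the trans,trans indane ester A2.
- Merits: C10 is set by asymmetric catalysis without loss of material. This is better than the chosen plan, which resolves racemic 10.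
- Weak points: A2 holds C7 only as an ester carbon and ring B has no substituent where K must go. The ester has to be turned into a diarylmethine bearing ring A and the hydroxyphenyl group with control of C7, and the seven-membered ring must then be closed by acylating ring B in the presence of the more nucleophilic C10 aryl ring. The chosen route avoids that selectivity problem by placing bromine on ring B at the outset.
- Comparison: the chosen plan is weaker in enantiocontrol, but ring A, K and C7 arrive as one piece and far fewer steps follow the indane.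

**Alternative 3:** Both a2–C7 and C7–C8 are cut and an anisate ester serves as a one-carbon linchpin. A dianion (aryllithium at a2, dienolate through K by deprotonation at C8) adds twice to the ester and closes the seven-membered ring as the tertiary alcohol A3.
- Merits: the step is polar and highly convergent, and the C7 aryl group arrives as a plain 4-methoxyphenyl. No tert-butyl groups and no dealkylation are needed, a real advantage in protecting-group economy.
- Weak points: the dianion needs a dearomatised dienolate of a hindered benzophenone next to an aryllithium, and the second addition is a reversible aldol to a diaryl ketone. The C7 hydroxyl must then be removed through a cation or a C7=C8 alkene, whose reduction has no clear bias toward H7 trans to H8.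
- Comparison: the chosen plan has the C7 hydrogen in place from the start and forms both centres in one kinetically controlled step. It pays for this with two extra deprotection operations and a ring closure without precedent.

Key step: step 11

## Route

Assumption: 14 and 15 are carried as mixtures of C8 epimers (C8 is left undefined in their SMILES) because both give the same planar radical; 10 is racemic and its SMILES shows the enantiomer that is carried on.

Step 1
Reactants: 1 3,5-dimethoxybenzoyl chloride
Product: 2 N,3,5-trimethoxy-N-methylbenzamide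
Conditions: MeNHOMe·HCl, Et3N, CH2Cl2, 0 °C → rt
Reagents that add atoms: N,O-dimethylhydroxylamine hydrochloride, CNOC.Cl
Why: Acylation of the hydroxylamine by the acid chloride (Weinreb amide formation); 2 serves both halves of the route.

Step 2
Reactants: 2 N,3,5-trimethoxy-N-methylbenzamide; 3 3,5-di-tert-butyl-4-hydroxybenzyl alcohol
Product: 4 2-[(3,5-di-tert-butyl-4-hydroxyphenyl)methyl]-N,3,5-trimethoxy-N-methylbenzamide
Conditions: CF3CO2H, CH2Cl2, 0 °C → rt
Reagents that add atoms: none
Why: Friedel–Crafts benzylation: acid ionises 3 to a benzyl cation stabilised as a protonated quinone methide, which attacks C2 of 2 (para to one methoxy group, ortho to the other), the site where 3,5-dimethoxybenzoyl derivatives take halogen and formyl electrophiles; the tert-butyl groups are stable to this acid at room temperature.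

Step 3
Reactants: 2 N,3,5-trimethoxy-N-methylbenzamide
Product: 5 2-bromo-N,3,5-trimethoxy-N-methylbenzamide
Conditions: NBS (1.0 equiv), MeCN, 0 °C → rt
Reagents that add atoms: N-bromosuccinimide, O=C1CCC(=O)N1Br
Why: Electrophilic aromatic bromination, directed para to a methoxy group to C2 as for the corresponding ester and aldehyde; one equivalent avoids the 2,6-dibromide.

Step 4
Reactants: 5 2-bromo-N,3,5-trimethoxy-N-methylbenzamide; 6 4-methoxybenzylmagnesium chloride
Product: 7 1-(2-bromo-3,5-dimethoxyphenyl)-2-(4-methoxyphenyl)ethan-1-one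
Conditions: THF, −78 → 0 °C; aq NH4Cl
Reagents that add atoms: none
Why: Weinreb ketone synthesis: the benzylic Grignard reagent adds once and the chelated adduct releases the ketone only on work-up; the aryl bromide does not exchange with a benzylic Grignard reagent.

Step 5
Reactants: 7 1-(2-bromo-3,5-dimethoxyphenyl)-2-(4-methoxyphenyl)ethan-1-one; 8 3,5-dimethoxybenzaldehyde
Product: 9 (E)-1-(2-bromo-3,5-dimethoxyphenyl)-3-(3,5-dimethoxyphenyl)-2-(4-methoxyphenyl)prop-2-en-1-one
Conditions: piperidine (cat.), AcOH (cat.), toluene, reflux, Dean–Stark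
Reagents that add atoms: none
Why: Knoevenagel condensation of the deoxybenzoin with the aromatic aldehyde, driven by removal of water; the alkene geometry (E expected to prevail) has no consequence for the next step.

Step 6
Reactants: 9 (E)-1-(2-bromo-3,5-dimethoxyphenyl)-3-(3,5-dimethoxyphenyl)-2-(4-methoxyphenyl)prop-2-en-1-one
Product: 10 (2RS,3RS)-7-bromo-3-(3,5-dimethoxyphenyl)-4,6-dimethoxy-2-(4-methoxyphenyl)-2,3-dihydro-1H-inden-1-one (racemic, trans)
Conditions: CF3CO2H, 60 °C
Reagents that add atoms: none
Why: Nazarov cyclisation: the O-protonated aryl vinyl ketone closes by conrotatory 4π electrocyclisation onto the only free ortho carbon of the bromodimethoxyphenyl ring, which is ortho and para to the methoxy groups, forming the ring B–C10 bond. C9 equilibrates through the enol to the trans isomer, so 10 should form as the racemic trans compound.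

Step 7
Reactants: 10 (2RS,3RS)-7-bromo-3-(3,5-dimethoxyphenyl)-4,6-dimethoxy-2-(4-methoxyphenyl)-2,3-dihydro-1H-inden-1-one
Product: 11 (1R,2S,3S)-7-bromo-3-(3,5-dimethoxyphenyl)-4,6-dimethoxy-2-(4-methoxyphenyl)-2,3-dihydro-1H-inden-1-ol
Conditions: RuCl[(R,R)-TsDPEN](p-cymene) (1 mol %), HCO2H/Et3N (5:2), CH2Cl2, 25 °C, stopped near half conversion; chromatography
Reagents that add atoms: none
Why: Noyori–Ikariya asymmetric transfer hydrogenation run as a kinetic resolution, a mode established for 3-aryl-1-indanones: the (R,R) catalyst delivers hydride to the carbonyl face that in (2S,3S)-10 lies anti to the C2 aryl group (matched), giving the 1R alcohol cis to that group, while the (2R,3R) enantiomer is mismatched and stays as ketone. This step fixes the absolute configuration of C9 and C10 for the rest of the route.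

Step 8
Reactants: 11 (1R,2S,3S)-7-bromo-3-(3,5-dimethoxyphenyl)-4,6-dimethoxy-2-(4-methoxyphenyl)-2,3-dihydro-1H-inden-1-ol; 4 2-[(3,5-di-tert-butyl-4-hydroxyphenyl)methyl]-N,3,5-trimethoxy-N-methylbenzamide
Product: 13 {2-[(3,5-di-tert-butyl-4-hydroxyphenyl)methyl]-3,5-dimethoxyphenyl}[(1S,2S,3R)-1-(3,5-dimethoxyphenyl)-3-hydroxy-5,7-dimethoxy-2-(4-methoxyphenyl)-2,3-dihydro-1H-inden-4-yl]methanone, via aryllithium alkoxide 12 (not isolated)
Conditions: 11, n-BuLi (2.1 equiv), THF, −78 °C; then 4 (pre-treated with n-BuLi, 1.0 equiv), −78 → 0 °C; aq NH4Cl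
Reagents that add atoms: none
Why: Bromine–lithium exchange on the lithium alkoxide gives 12, which is acylated by the Weinreb amide; the chelated adduct stops at the ketone K, and the tri-ortho-substituted product resists a second addition. No stereocentre is involved.

Step 9
Reactants: 13 {2-[(3,5-di-tert-butyl-4-hydroxyphenyl)methyl]-3,5-dimethoxyphenyl}[(1S,2S,3R)-1-(3,5-dimethoxyphenyl)-3-hydroxy-5,7-dimethoxy-2-(4-methoxyphenyl)-2,3-dihydro-1H-inden-4-yl]methanone
Product: 14 [(1S,2S)-3-bromo-1-(3,5-dimethoxyphenyl)-5,7-dimethoxy-2-(4-methoxyphenyl)-2,3-dihydro-1H-inden-4-yl]{2-[(3,5-di-tert-butyl-4-hydroxyphenyl)methyl]-3,5-dimethoxyphenyl}methanone (both epimers at the bromine-bearing carbon, C8)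
Conditions: CBr4, PPh3, CH2Cl2, 0 °C
Reagents that add atoms: carbon tetrabromide, BrC(Br)(Br)Br
Why: Appel bromination of the secondary benzylic alcohol under neutral conditions, chosen to avoid ionisation toward the indene; the hindered phenol is inert, and the configuration at C8 does not matter because both epimers give the same radical.

Step 10
Reactants: 14 [(1S,2S)-3-bromo-1-(3,5-dimethoxyphenyl)-5,7-dimethoxy-2-(4-methoxyphenyl)-2,3-dihydro-1H-inden-4-yl]{2-[(3,5-di-tert-butyl-4-hydroxyphenyl)methyl]-3,5-dimethoxyphenyl}methanone
Product: 15 2,6-di-tert-butyl-4-({2-[(1S,2S)-3-bromo-1-(3,5-dimethoxyphenyl)-5,7-dimethoxy-2-(4-methoxyphenyl)-2,3-dihydro-1H-indene-4-carbonyl]-4,6-dimethoxyphenyl}methylidene)cyclohexa-2,5-dien-1-one (both C8 epimers)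
Conditions: DDQ (1.05 equiv), CH2Cl2, 0 °C; filtration through basic alumina
Reagents that add atoms: none
Why: Dehydrogenation of a 4-benzyl-2,6-di-tert-butylphenol to its para-quinone methide (hydride abstraction from C7, then loss of the phenol proton), a classical entry to these compounds; the benzylic bromide and the methyl ethers should not react at 0 °C, and the symmetric quinoid ring excludes alkene isomers.

Step 11
Reactants: 15 2,6-di-tert-butyl-4-({2-[(1S,2S)-3-bromo-1-(3,5-dimethoxyphenyl)-5,7-dimethoxy-2-(4-methoxyphenyl)-2,3-dihydro-1H-indene-4-carbonyl]-4,6-dimethoxyphenyl}methylidene)cyclohexa-2,5-dien-1-one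
Product: 16 (7S,8R,9S,10S)-tetracyclic ketone: the skeleton of 18 with 3,5-di-tert-butyl-4-hydroxyphenyl on C7, 4-methoxyphenyl on C9, 3,5-dimethoxyphenyl on C10 and two methoxy groups on each of rings A and B
Conditions: fac-Ir(ppy)3 (1 mol %), Hantzsch ester (1.5 equiv), i-Pr2NEt (2 equiv), degassed MeCN/CH2Cl2, 0.005 M, 450 nm LEDs, 25 °C
Reagents that add atoms: none
Why: Proposed new method: excited fac-Ir(ppy)3 (trivalent iridium) passes one electron to 15, directly into the C8–Br bond or by way of the more easily reduced quinone methide, and loss of bromide leaves the same planar benzylic C8 radical from either epimer; this radical adds to the electron-poor methide carbon C7, and the persistent 2,6-di-tert-butylphenoxyl radical so formed is reduced and protonated by the Hantzsch ester, which makes the sequence irreversible, while the amine takes up HBr and helps return tetravalent iridium to the trivalent state. The closest known reaction type is the intermolecular reductive 1,6-addition of alkyl and benzyl halides to para-quinone methides under photoredox or zinc mediation; its use to close a ring is new. The seven-membered ring closes 7-exo-trig, and the tri-ortho-substituted benzophenone K already holds C7 within reach of C8 and leaves few rotors to freeze. C8 is controlled by C9: the 4-methoxyphenyl group on C9 shields one face of the indanyl radical, so C7 bonds anti to it. C7 is controlled in the same transition state: with ring A gauche to ring B about the forming bond, the bulky quinoid ring lies anti to ring B and away from C9, which places H7 trans to H8 and the two large groups pseudo-equatorial. The step needs ring closure to outrun hydrogen transfer to the C8 radical and reduction of the quinone methide; high dilution, a limited charge of hydrogen donor and the intramolecular position of the acceptor serve this, and the hindered amine is meant to spare the bromide from elimination.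

Step 12
Reactants: 16 (7S,8R,9S,10S)-tetracyclic ketone with 3,5-di-tert-butyl-4-hydroxyphenyl on C7 (hexamethyl ether)
Product: 17 (7S,8R,9S,10S)-hexamethyl ether of 18: 4-hydroxyphenyl on C7, 4-methoxyphenyl on C9, 3,5-dimethoxyphenyl on C10, two methoxy groups on each of rings A and B
Conditions: AlCl3 (6 equiv), MeNO2, toluene, 25 °C
Reagents that add atoms: none
Why: Retro-Friedel–Crafts de-tert-butylation with transfer of both tert-butyl groups to toluene, the standard way to unmask the parent phenol in adducts of these quinone methides; nitromethane tempers AlCl3 so that the methyl ethers and the C7–aryl bond should persist.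

Step 13
Reactants: 17 (7S,8R,9S,10S)-hexamethyl ether of 18
Product: 18 target heptaphenol, (7S,8R,9S,10S)
Conditions: BBr3 (excess), CH2Cl2, −78 °C → rt; MeOH, then H2O
Reagents that add atoms: none
Why: Lewis-acid cleavage of the six aryl methyl ethers, the usual final step for permethylated resveratrol oligomers; the benzylic methines carry no leaving group and should not epimerise.

## Compound list

1 | 3,5-dimethoxybenzoyl chloride | COc1cc(cc(OC)c1)C(Cl)=O | starting material
2 | N,3,5-trimethoxy-N-methylbenzamide | CON(C)C(=O)c1cc(OC)cc(OC)c1 | intermediate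
3 | 3,5-di-tert-butyl-4-hydroxybenzyl alcohol | CC(C)(C)c1cc(CO)cc(C(C)(C)C)c1O | starting material
4 | 2-[(3,5-di-tert-butyl-4-hydroxyphenyl)methyl]-N,3,5-trimethoxy-N-methylbenzamide | CON(C)C(=O)c1cc(OC)cc(OC)c1Cc1cc(C(C)(C)C)c(O)c(C(C)(C)C)c1 | intermediate
5 | 2-bromo-N,3,5-trimethoxy-N-methylbenzamide | CON(C)C(=O)c1cc(OC)cc(OC)c1Br | intermediate
6 | 4-methoxybenzylmagnesium chloride | COc1ccc(C[Mg]Cl)cc1 | starting material
7 | 1-(2-bromo-3,5-dimethoxyphenyl)-2-(4-methoxyphenyl)ethan-1-one | COc1ccc(CC(=O)c2cc(OC)cc(OC)c2Br)cc1 | intermediate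
8 | 3,5-dimethoxybenzaldehyde | COc1cc(C=O)cc(OC)c1 | starting material
9 | (E)-1-(2-bromo-3,5-dimethoxyphenyl)-3-(3,5-dimethoxyphenyl)-2-(4-methoxyphenyl)prop-2-en-1-one | O=C(c1cc(OC)cc(OC)c1Br)/C(=C/c1cc(OC)cc(OC)c1)c1ccc(OC)cc1 | intermediate
10 | (2RS,3RS)-7-bromo-3-(3,5-dimethoxyphenyl)-4,6-dimethoxy-2-(4-methoxyphenyl)-2,3-dihydro-1H-inden-1-one, racemic trans isomer (SMILES shows the 2S,3S enantiomer) | Brc1c(OC)cc(OC)c2c1C(=O)[C@H](c1ccc(OC)cc1)[C@H]2c1cc(OC)cc(OC)c1 | intermediate
11 | (1R,2S,3S)-7-bromo-3-(3,5-dimethoxyphenyl)-4,6-dimethoxy-2-(4-methoxyphenyl)-2,3-dihydro-1H-inden-1-ol | Brc1c(OC)cc(OC)c2c1[C@H](O)[C@H](c1ccc(OC)cc1)[C@H]2c1cc(OC)cc(OC)c1 | intermediate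
12 | lithium (1R,2S,3S)-3-(3,5-dimethoxyphenyl)-7-lithio-4,6-dimethoxy-2-(4-methoxyphenyl)-2,3-dihydro-1H-inden-1-olate | [Li]c1c(OC)cc(OC)c2c1[C@H](O[Li])[C@H](c1ccc(OC)cc1)[C@H]2c1cc(OC)cc(OC)c1 | intermediate
13 | {2-[(3,5-di-tert-butyl-4-hydroxyphenyl)methyl]-3,5-dimethoxyphenyl}[(1S,2S,3R)-1-(3,5-dimethoxyphenyl)-3-hydroxy-5,7-dimethoxy-2-(4-methoxyphenyl)-2,3-dihydro-1H-inden-4-yl]methanone | O=C(c1cc(OC)cc(OC)c1Cc1cc(C(C)(C)C)c(O)c(C(C)(C)C)c1)c1c(OC)cc(OC)c2c1[C@H](O)[C@H](c1ccc(OC)cc1)[C@H]2c1cc(OC)cc(OC)c1 | intermediate
14 | [(1S,2S)-3-bromo-1-(3,5-dimethoxyphenyl)-5,7-dimethoxy-2-(4-methoxyphenyl)-2,3-dihydro-1H-inden-4-yl]{2-[(3,5-di-tert-butyl-4-hydroxyphenyl)methyl]-3,5-dimethoxyphenyl}methanone, both C8 epimers | O=C(c1cc(OC)cc(OC)c1Cc1cc(C(C)(C)C)c(O)c(C(C)(C)C)c1)c1c(OC)cc(OC)c2c1C(Br)[C@H](c1ccc(OC)cc1)[C@H]2c1cc(OC)cc(OC)c1 | intermediate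
15 | 2,6-di-tert-butyl-4-({2-[(1S,2S)-3-bromo-1-(3,5-dimethoxyphenyl)-5,7-dimethoxy-2-(4-methoxyphenyl)-2,3-dihydro-1H-indene-4-carbonyl]-4,6-dimethoxyphenyl}methylidene)cyclohexa-2,5-dien-1-one, both C8 epimers | O=C(c1cc(OC)cc(OC)c1C=C1C=C(C(C)(C)C)C(=O)C(C(C)(C)C)=C1)c1c(OC)cc(OC)c2c1C(Br)[C@H](c1ccc(OC)cc1)[C@H]2c1cc(OC)cc(OC)c1 | intermediate
16 | (7S,8R,9S,10S)-tetracyclic ketone, hexamethyl ether with 3,5-di-tert-butyl-4-hydroxyphenyl on C7 | O=C1c2cc(OC)cc(OC)c2[C@H](c2cc(C(C)(C)C)c(O)c(C(C)(C)C)c2)[C@@H]2c3c1c(OC)cc(OC)c3[C@H](c1cc(OC)cc(OC)c1)[C@H]2c1ccc(OC)cc1 | intermediate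
17 | (7S,8R,9S,10S)-hexamethyl ether of the target with free 4-hydroxyphenyl on C7 | O=C1c2cc(OC)cc(OC)c2[C@H](c2ccc(O)cc2)[C@@H]2c3c1c(OC)cc(OC)c3[C@H](c1cc(OC)cc(OC)c1)[C@H]2c1ccc(OC)cc1 | intermediate
18 | CNP0116600.1, (7S,8R,9S,10S)-heptaphenol | O=C1c2cc(O)cc(O)c2[C@H](c2ccc(O)cc2)[C@@H]2c3c1c(O)cc(O)c3[C@H](c1cc(O)cc(O)c1)[C@H]2c1ccc(O)cc1 | target

Total steps: 13. Longest linear sequence: 12 steps (1 → 2 → 5 → 7 → 9 → 10 → 11 → 13 → 14 → 15 → 16 → 17 → 18); the ring A branch (step 2) joins at step 8.

## Least certain steps

**Step 11 (key step).** Most likely failure: the chain is intercepted before the ring closes. The quinone methide is the more easily reduced group, so electron and proton transfer to it, or hydrogen transfer to the stabilised C8 radical, may outrun a seven-membered closure through a hindered benzylic radical. The amine may also remove HBr toward the conjugated indene, and the C7 face is held only by a conformational preference.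

Fallback, from 11 and 4 back to 16, reversing the order of bond formation so that each step has precedent. 11 is brominated (CBr4, PPh3) to (2S,3S)-1,7-dibromo-3-(3,5-dimethoxyphenyl)-4,6-dimethoxy-2-(4-methoxyphenyl)-2,3-dihydro-1H-indene F1. 4 is dehydrogenated with DDQ to the quinone methide 2-[(3,5-di-tert-butyl-4-oxocyclohexa-2,5-dien-1-ylidene)methyl]-N,3,5-trimethoxy-N-methylbenzamide F2. Zinc dust (THF, aq NH4Cl) joins the benzylic carbon of F1 to the methide carbon of F2 in the known intermolecular mode, anti to the C9 aryl group, giving the open-chain adduct 2-{[(1R,2S,3S)-7-bromo-3-(3,5-dimethoxyphenyl)-4,6-dimethoxy-2-(4-methoxyphenyl)-2,3-dihydro-1H-inden-1-yl](3,5-di-tert-butyl-4-hydroxyphenyl)methyl}-N,3,5-trimethoxy-N-methylbenzamide F3 as C7 epimers. tert-Butyllithium deprotonates the phenol and exchanges the ring B bromine to the aryllithium phenoxide F4, which closes the seven-membered ring on the Weinreb amide (Parham cyclisation) to 16 and its C7 epimer, the (7R,8R,9S,10S) ketone F5. F5 is separated and should be equilibrated to 16 with t-BuOK in DMSO through the dienolate that K makes possible.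

**Step 9.** Most likely failure: loss of HBr by E1 or E2 during the substitution or on silica. The alkene formed would be conjugated with ring B and the C9 aryl group, and the alkoxyphosphonium intermediate is hindered toward bromide attack.

Fallback, from 13 back to 16 without any halide, generating the same C8 radical by oxidation. 13 is treated with oxalyl chloride and then water to give the hydrogen oxalate 2-oxo-2-{[(1R,2S,3S)-7-{2-[(3,5-di-tert-butyl-4-hydroxyphenyl)methyl]-3,5-dimethoxybenzoyl}-3-(3,5-dimethoxyphenyl)-4,6-dimethoxy-2-(4-methoxyphenyl)-2,3-dihydro-1H-inden-1-yl]oxy}acetic acid F6. DDQ converts it to the corresponding quinone methide hydrogen oxalate F7. Its caesium salt (Cs2CO3) is oxidised by excited Ir[dF(CF3)ppy]2(dtbbpy)PF6 under blue light and loses two molecules of CO2, the known way to alkyl radicals from alcohol oxalates. The C8 radical closes onto C7 as in step 11, and the phenoxyl radical is reduced by the divalent iridium formed, so no stoichiometric reductant is present to attack the quinone methide.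

**Step 7.** Most likely failure: a small rate difference between the enantiomers of 10. The C2 and C3 aryl groups shield opposite faces of the carbonyl and the 7-bromo substituent crowds it, so catalyst control may not dominate, and epimerisation at C2 in the amine medium can leak material into diastereomeric alcohols.

Fallback, from 10 back to 11 by classical resolution. NaBH4 reduces racemic 10 to 11 together with its enantiomer (1S,2R,3R)-7-bromo-3-(3,5-dimethoxyphenyl)-4,6-dimethoxy-2-(4-methoxyphenyl)-2,3-dihydro-1H-inden-1-ol F8. Esterification with (S)-2-methoxy-2-phenylacetic acid (DCC, DMAP) gives the diastereomeric esters (1R,2S,3S)-7-bromo-3-(3,5-dimethoxyphenyl)-4,6-dimethoxy-2-(4-methoxyphenyl)-2,3-dihydro-1H-inden-1-yl (S)-2-methoxy-2-phenylacetate F9 and its (1S,2R,3R) counterpart F10, which are separated by crystallisation or chromatography. Hydrolysis of F9 (LiOH, THF/H2O) returns 11.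

**Step 8.** Most likely failure: slow acylation through steric congestion. The aryllithium sits between a methoxy group and the C8 alkoxide, and the amide carries an ortho benzyl group, so proton transfer to the aryllithium or base-induced loss of the N-methoxy group may take over and give debrominated indanol.

Fallback, from 4 and 12 back to 13 through the less demanding aldehyde. LiAlH4 reduces 4 to 2-[(3,5-di-tert-butyl-4-hydroxyphenyl)methyl]-3,5-dimethoxybenzaldehyde F11. 12 adds to F11 to give the diol [(1S,2S,3R)-1-(3,5-dimethoxyphenyl)-3-hydroxy-5,7-dimethoxy-2-(4-methoxyphenyl)-2,3-dihydro-1H-inden-4-yl]{2-[(3,5-di-tert-butyl-4-hydroxyphenyl)methyl]-3,5-dimethoxyphenyl}methanol F12. Swern oxidation of both carbinols gives the diketone (2S,3S)-7-{2-[(3,5-di-tert-butyl-4-hydroxyphenyl)methyl]-3,5-dimethoxybenzoyl}-3-(3,5-dimethoxyphenyl)-4,6-dimethoxy-2-(4-methoxyphenyl)-2,3-dihydro-1H-inden-1-one F13. NaBH4 at 0 °C should reduce only the indanone carbonyl, anti to the C2 aryl group, since K is a deactivated, tri-ortho-substituted benzophenone; this returns 13.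

**Step 12.** Most likely failure: over-reaction of the Lewis acid. Chelation-assisted cleavage of the methyl ether ortho to K, or transfer of the whole C7 aryl group by the same ipso-protonation path that removes the tert-butyl groups, may accompany dealkylation.

Fallback, from 16 back to 18 with the order of the two deprotections reversed. BBr3 first cleaves the six methyl ethers of 16 to the (7S,8R,9S,10S)-heptaphenol still carrying the two tert-butyl groups F14. The tert-butyl groups are then transferred to toluene with CF3SO3H, which gives 18 directly and removes any concern about partial ether cleavage.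

## Further compounds

F1 | step 11 | (2S,3S)-1,7-dibromo-3-(3,5-dimethoxyphenyl)-4,6-dimethoxy-2-(4-methoxyphenyl)-2,3-dihydro-1H-indene, both C1 epimers | Brc1c(OC)cc(OC)c2c1C(Br)[C@H](c1ccc(OC)cc1)[C@H]2c1cc(OC)cc(OC)c1
F2 | step 11 | 2-[(3,5-di-tert-butyl-4-oxocyclohexa-2,5-dien-1-ylidene)methyl]-N,3,5-trimethoxy-N-methylbenzamide | CON(C)C(=O)c1cc(OC)cc(OC)c1C=C1C=C(C(C)(C)C)C(=O)C(C(C)(C)C)=C1
F3 | step 11 | 2-{[(1R,2S,3S)-7-bromo-3-(3,5-dimethoxyphenyl)-4,6-dimethoxy-2-(4-methoxyphenyl)-2,3-dihydro-1H-inden-1-yl](3,5-di-tert-butyl-4-hydroxyphenyl)methyl}-N,3,5-trimethoxy-N-methylbenzamide, both C7 epimers | CON(C)C(=O)c1cc(OC)cc(OC)c1C(c1cc(C(C)(C)C)c(O)c(C(C)(C)C)c1)[C@@H]1c2c(Br)c(OC)cc(OC)c2[C@H](c2cc(OC)cc(OC)c2)[C@H]1c1ccc(OC)cc1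
F4 | step 11 | aryllithium lithium phenoxide derived from F3 | CON(C)C(=O)c1cc(OC)cc(OC)c1C(c1cc(C(C)(C)C)c(O[Li])c(C(C)(C)C)c1)[C@@H]1c2c([Li])c(OC)cc(OC)c2[C@H](c2cc(OC)cc(OC)c2)[C@H]1c1ccc(OC)cc1
F5 | step 11 | (7R,8R,9S,10S)-C7 epimer of 16 | O=C1c2cc(OC)cc(OC)c2[C@@H](c2cc(C(C)(C)C)c(O)c(C(C)(C)C)c2)[C@@H]2c3c1c(OC)cc(OC)c3[C@H](c1cc(OC)cc(OC)c1)[C@H]2c1ccc(OC)cc1
F6 | step 9 | 2-oxo-2-{[(1R,2S,3S)-7-{2-[(3,5-di-tert-butyl-4-hydroxyphenyl)methyl]-3,5-dimethoxybenzoyl}-3-(3,5-dimethoxyphenyl)-4,6-dimethoxy-2-(4-methoxyphenyl)-2,3-dihydro-1H-inden-1-yl]oxy}acetic acid | O=C(c1cc(OC)cc(OC)c1Cc1cc(C(C)(C)C)c(O)c(C(C)(C)C)c1)c1c(OC)cc(OC)c2c1[C@H](OC(=O)C(O)=O)[C@H](c1ccc(OC)cc1)[C@H]2c1cc(OC)cc(OC)c1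
F7 | step 9 | quinone methide hydrogen oxalate: F6 with the benzylphenol dehydrogenated to the 3,5-di-tert-butyl-4-oxocyclohexa-2,5-dien-1-ylidene methide | O=C(c1cc(OC)cc(OC)c1C=C1C=C(C(C)(C)C)C(=O)C(C(C)(C)C)=C1)c1c(OC)cc(OC)c2c1[C@H](OC(=O)C(O)=O)[C@H](c1ccc(OC)cc1)[C@H]2c1cc(OC)cc(OC)c1
F8 | step 7 | (1S,2R,3R)-7-bromo-3-(3,5-dimethoxyphenyl)-4,6-dimethoxy-2-(4-methoxyphenyl)-2,3-dihydro-1H-inden-1-ol | Brc1c(OC)cc(OC)c2c1[C@@H](O)[C@@H](c1ccc(OC)cc1)[C@@H]2c1cc(OC)cc(OC)c1
F9 | step 7 | (1R,2S,3S)-7-bromo-3-(3,5-dimethoxyphenyl)-4,6-dimethoxy-2-(4-methoxyphenyl)-2,3-dihydro-1H-inden-1-yl (S)-2-methoxy-2-phenylacetate | Brc1c(OC)cc(OC)c2c1[C@H](OC(=O)[C@@H](OC)c1ccccc1)[C@H](c1ccc(OC)cc1)[C@H]2c1cc(OC)cc(OC)c1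
F10 | step 7 | (1S,2R,3R)-7-bromo-3-(3,5-dimethoxyphenyl)-4,6-dimethoxy-2-(4-methoxyphenyl)-2,3-dihydro-1H-inden-1-yl (S)-2-methoxy-2-phenylacetate | Brc1c(OC)cc(OC)c2c1[C@@H](OC(=O)[C@@H](OC)c1ccccc1)[C@@H](c1ccc(OC)cc1)[C@@H]2c1cc(OC)cc(OC)c1
F11 | step 8 | 2-[(3,5-di-tert-butyl-4-hydroxyphenyl)methyl]-3,5-dimethoxybenzaldehyde | O=Cc1cc(OC)cc(OC)c1Cc1cc(C(C)(C)C)c(O)c(C(C)(C)C)c1
F12 | step 8 | [(1S,2S,3R)-1-(3,5-dimethoxyphenyl)-3-hydroxy-5,7-dimethoxy-2-(4-methoxyphenyl)-2,3-dihydro-1H-inden-4-yl]{2-[(3,5-di-tert-butyl-4-hydroxyphenyl)methyl]-3,5-dimethoxyphenyl}methanol, both carbinol epimers | OC(c1cc(OC)cc(OC)c1Cc1cc(C(C)(C)C)c(O)c(C(C)(C)C)c1)c1c(OC)cc(OC)c2c1[C@H](O)[C@H](c1ccc(OC)cc1)[C@H]2c1cc(OC)cc(OC)c1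
F13 | step 8 | (2S,3S)-7-{2-[(3,5-di-tert-butyl-4-hydroxyphenyl)methyl]-3,5-dimethoxybenzoyl}-3-(3,5-dimethoxyphenyl)-4,6-dimethoxy-2-(4-methoxyphenyl)-2,3-dihydro-1H-inden-1-one | O=C(c1cc(OC)cc(OC)c1Cc1cc(C(C)(C)C)c(O)c(C(C)(C)C)c1)c1c(OC)cc(OC)c2c1C(=O)[C@H](c1ccc(OC)cc1)[C@H]2c1cc(OC)cc(OC)c1
F14 | step 12 | (7S,8R,9S,10S)-heptaphenol with 3,5-di-tert-butyl-4-hydroxyphenyl on C7 | O=C1c2cc(O)cc(O)c2[C@H](c2cc(C(C)(C)C)c(O)c(C(C)(C)C)c2)[C@@H]2c3c1c(O)cc(O)c3[C@H](c1cc(O)cc(O)c1)[C@H]2c1ccc(O)cc1
A1 | alternative 1 | methyl 2-{[3-(3,5-dimethoxyphenyl)-6-ethoxy-4-hydroxy-2-(4-methoxyphenyl)-2,3-dihydro-1H-inden-1-yl](4-methoxyphenyl)methyl}-3,5-dimethoxybenzoate, all-trans, configuration as in the SMILES | COC(=O)c1cc(OC)cc(OC)c1[C@H](c1ccc(OC)cc1)[C@@H]1c2cc(OCC)cc(O)c2[C@H](c2cc(OC)cc(OC)c2)[C@H]1c1ccc(OC)cc1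
A2 | alternative 2 | methyl trans,trans-3-(3,5-dimethoxyphenyl)-4,6-dimethoxy-2-(4-methoxyphenyl)-2,3-dihydro-1H-indene-1-carboxylate, configuration as in the SMILES | COC(=O)[C@@H]1c2cc(OC)cc(OC)c2[C@H](c2cc(OC)cc(OC)c2)[C@H]1c1ccc(OC)cc1
A3 | alternative 3 | tetracyclic C7 tertiary alcohol: hexamethyl ether skeleton of 18 with hydroxyl and 4-methoxyphenyl on C7, C7 configuration open | O=C1c2cc(OC)cc(OC)c2C(O)(c2ccc(OC)cc2)[C@@H]2c3c1c(OC)cc(OC)c3[C@H](c1cc(OC)cc(OC)c1)[C@H]2c1ccc(OC)cc1
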